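**Retrosynthetic overview**

1. Target 16 comes from the (2R,3R)-3-hydroxy tribenzyl ether 14 by O-acetylation and hydrogenolysis of the three benzyl ethers.
2. 14 comes from the flat, achiral chromone 7 and arylzinc 10 in one flask: Rh-catalysed enantioselective 1,4-arylation with silyl capture forms the C2–aryl bond and the C2 stereocentre, and Rubottom oxidation of the enol silane installs the C3 oxygen trans to the new aryl group.
3. Enabling feature: in the pyranone ring (O1–C2–C3–C4=O) C2 is the β-carbon of the C4 ketone. At the chromone level C2=C3–C4=O is a vinylogous ester that accepts an aryl–metal at C2 and releases its enolate at C3–C4, exactly where the target carries its oxygen.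
4. 7 comes from 2-hydroxyacetophenone 5 by enaminone cyclisation; 5 comes from phloroacetophenone 1 by bis-benzylation, Elbs para-hydroxylation and methylation.
5. Ring order: ring A is bought, the pyranone ring is closed in step 4, and ring B is attached intact in step 6.

Key step: step 6

Assumption: the (S)-BINAP–rhodium catalyst is taken to deliver the aryl group to the C2 face that gives the 2S enol silane (2R once C3 carries oxygen, by the change in CIP priorities); if the sense proves opposite, (R)-BINAP is used with no other change.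

**Route**

Step 1
Reactants: 1 2′,4′,6′-trihydroxyacetophenone
Product: 2 1-[2,4-bis(benzyloxy)-6-hydroxyphenyl]ethanone
Conditions: BnBr (2.1 equiv), K2CO3, DMF, rt
Reagents that add atoms: benzyl bromide, BrCc1ccccc1
Why: Williamson etherification; after the para and one ortho hydroxyl are benzylated, the remaining ortho hydroxyl is locked in a hydrogen bond to the acetyl carbonyl and should stay free.

Step 2
Reactants: 2 1-[2,4-bis(benzyloxy)-6-hydroxyphenyl]ethanone
Product: 4 1-[2,4-bis(benzyloxy)-3,6-dihydroxyphenyl]ethanone, via aryl sulfate 3 (not isolated)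
Conditions: K2S2O8, aq KOH, pyridine, 0 °C to rt; then 2 M HCl, toluene, 70 °C
Reagents that add atoms: potassium peroxodisulfate, [K+].[K+].[O-]S(=O)(=O)OOS(=O)(=O)[O-]
Why: Elbs persulfate oxidation; the phenoxide attacks the peroxide oxygen through its only free para carbon (between the two benzyloxy groups), and acid hydrolysis of the aryl sulfate should give the hydroquinone.

Step 3
Reactants: 4 1-[2,4-bis(benzyloxy)-3,6-dihydroxyphenyl]ethanone
Product: 5 1-[2,4-bis(benzyloxy)-6-hydroxy-3-methoxyphenyl]ethanone
Conditions: MeI (1.1 equiv), K2CO3, acetone, rt, N2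
Reagents that add atoms: methyl iodide, CI
Why: Williamson etherification; the C6 hydroxyl is chelated to the acetyl carbonyl, so the non-chelated C3 hydroxyl should be methylated selectively.

Step 4
Reactants: 5 1-[2,4-bis(benzyloxy)-6-hydroxy-3-methoxyphenyl]ethanone
Product: 7 5,7-bis(benzyloxy)-6-methoxy-4H-chromen-4-one, via enaminone 6 (not isolated)
Conditions: DMF-DMA, toluene, 100 °C; then 2 M HCl, CH2Cl2, rt
Reagents that add atoms: N,N-dimethylformamide dimethyl acetal, COC(OC)N(C)C
Why: Enaminone route to chromones; condensation at the methyl ketone, then acid-promoted 6-endo addition of the phenol to the enaminone and loss of dimethylamine should close the pyranone ring.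

Step 5
Reactants: 8 1-(benzyloxy)-4-bromobenzene
Product: 10 [4-(benzyloxy)phenyl]zinc chloride, via Grignard reagent 9 (not isolated)
Conditions: Mg, THF, 40 °C; then ZnCl2, THF, 0 °C to rt (solution used directly)
Reagents that add atoms: zinc chloride, Cl[Zn]Cl
Why: Magnesium insertion into the aryl bromide followed by Mg-to-Zn transmetalation should give the arylzinc chloride; the benzyl ether is inert to both.

Step 6
Reactants: 7 5,7-bis(benzyloxy)-6-methoxy-4H-chromen-4-one; 10 [4-(benzyloxy)phenyl]zinc chloride
Product: 14 (2R,3R)-5,7-bis(benzyloxy)-2-[4-(benzyloxy)phenyl]-3-hydroxy-6-methoxychroman-4-one, via enol silane 11 (not isolated), via silyloxy epoxide 12 (not isolated), via 3-silyloxy ketone 13 (not isolated)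
Conditions: [RhCl(C2H4)2]2/(S)-BINAP (cat.), Me3SiCl, THF, 20 °C; cold pH 7 buffer wash, crude 11; DMDO (1.1 equiv), acetone/CH2Cl2, −40 to 0 °C; then aq citric acid, THF, rt
Reagents that add atoms: dimethyldioxirane, CC1(C)OO1
Why: Aryl transfer from zinc to Rh(I)–BINAP gives an aryl–rhodium species that inserts the C2=C3 bond of the vinylogous ester 7 with the aryl group going to C2, and the resulting oxa-π-allyl rhodium enolate is silylated at O4 by Me3SiCl to give enol silane 11 faster than it can be protonated or open the ring by β-aryloxide elimination; DMDO then epoxidises C3=C4 of 11 to 12, which rearranges by 1,4-silyl shift to 13 and is desilylated to 14 (Rubottom oxidation). The closest known reaction types are the Rh/BINAP-catalysed asymmetric 1,4-addition of arylzinc chlorides with Me3SiCl to 4-quinolones and 2,3-dihydro-4-pyridones, the Rh-catalysed asymmetric 1,4-addition of arylboron reagents to chromones, and the Rubottom oxidation of flavanone enol silanes. No ring of the target is closed here; the only ring formed is the transient oxirane of 12 (concerted oxygen-atom transfer to C3=C4), which opens again. C2 is set by the chiral ligand, which differentiates the two faces of the planar chromone in the migratory insertion (reagent control), and C3 is set by the C2 stereocentre, because the oxidant should add to the enol silane on the face anti to the 2-aryl group so that the C3–O bond ends trans to it (substrate control), giving 2R,3R. The step needs 1,4- over 1,2-addition, secured by the low carbonyl affinity of arylzinc and arylrhodium species; regiospecific enolate capture, secured because the enolate is born at C3–C4 and silylated in situ; and chemoselective oxidation of the enol silane beside three benzyl ethers and a trialkoxyarene, secured by its much higher nucleophilicity at low temperature with about one equivalent of DMDO.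

Step 7
Reactants: 14 (2R,3R)-5,7-bis(benzyloxy)-2-[4-(benzyloxy)phenyl]-3-hydroxy-6-methoxychroman-4-one
Product: 15 (2R,3R)-5,7-bis(benzyloxy)-2-[4-(benzyloxy)phenyl]-6-methoxy-4-oxochroman-3-yl acetate
Conditions: Ac2O, pyridine, DMAP (cat.), CH2Cl2, 0 °C
Reagents that add atoms: acetic anhydride, CC(=O)OC(C)=O
Why: DMAP-catalysed O-acylation of the only free hydroxyl; the weak base and low temperature should avoid enolisation at C3 and ring opening, so both stereocentres are retained.

Step 8
Reactants: 15 (2R,3R)-5,7-bis(benzyloxy)-2-[4-(benzyloxy)phenyl]-6-methoxy-4-oxochroman-3-yl acetate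
Product: 16 6-methoxyaromadendrin 3-O-acetate [(2R,3R)-5,7-dihydroxy-2-(4-hydroxyphenyl)-6-methoxy-4-oxochroman-3-yl acetate]
Conditions: H2 (1 atm), 10% Pd/C, EtOAc/THF, rt
Reagents that add atoms: none
Why: Pd-catalysed hydrogenolysis of the three aryl benzyl ethers in a neutral, non-nucleophilic medium should leave the C3 acetate, the C4 ketone and both stereocentres untouched.

**Compound list**

1 | 2′,4′,6′-trihydroxyacetophenone | CC(=O)c1c(O)cc(O)cc1O | starting material
2 | 1-[2,4-bis(benzyloxy)-6-hydroxyphenyl]ethanone | CC(=O)c1c(O)cc(OCc2ccccc2)cc1OCc1ccccc1 | intermediate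
3 | potassium 3-acetyl-2,6-bis(benzyloxy)-4-hydroxyphenyl sulfate | CC(=O)c1c(O)cc(OCc2ccccc2)c(OS(=O)(=O)[O-])c1OCc1ccccc1.[K+] | intermediate
4 | 1-[2,4-bis(benzyloxy)-3,6-dihydroxyphenyl]ethanone | CC(=O)c1c(O)cc(OCc2ccccc2)c(O)c1OCc1ccccc1 | intermediate
5 | 1-[2,4-bis(benzyloxy)-6-hydroxy-3-methoxyphenyl]ethanone | CC(=O)c1c(O)cc(OCc2ccccc2)c(OC)c1OCc1ccccc1 | intermediate
6 | (E)-1-[2,4-bis(benzyloxy)-6-hydroxy-3-methoxyphenyl]-3-(dimethylamino)prop-2-en-1-one | CN(C)/C=C/C(=O)c1c(O)cc(OCc2ccccc2)c(OC)c1OCc1ccccc1 | intermediate
7 | 5,7-bis(benzyloxy)-6-methoxy-4H-chromen-4-one | COc1c(OCc2ccccc2)cc2occc(=O)c2c1OCc1ccccc1 | intermediate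
8 | 1-(benzyloxy)-4-bromobenzene | Brc1ccc(OCc2ccccc2)cc1 | starting material
9 | [4-(benzyloxy)phenyl]magnesium bromide | Br[Mg]c1ccc(OCc2ccccc2)cc1 | intermediate
10 | [4-(benzyloxy)phenyl]zinc chloride | Cl[Zn]c1ccc(OCc2ccccc2)cc1 | intermediate
11 | (2S)-5,7-bis(benzyloxy)-2-[4-(benzyloxy)phenyl]-6-methoxy-4-[(trimethylsilyl)oxy]-2H-chromene | COc1c(OCc3ccccc3)cc2c(c1OCc1ccccc1)C(O[Si](C)(C)C)=C[C@@H](c1ccc(OCc3ccccc3)cc1)O2 | intermediate
12 | 3,4-epoxide of 11, 5,7-bis(benzyloxy)-2-[4-(benzyloxy)phenyl]-3,4-epoxy-6-methoxy-4-[(trimethylsilyl)oxy]chromane, oxirane oxygen anti to the 2-aryl group | COc1c(OCc3ccccc3)cc2c(c1OCc1ccccc1)[C@]3(O[Si](C)(C)C)O[C@@H]3[C@@H](c1ccc(OCc4ccccc4)cc1)O2 | intermediate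
13 | (2R,3R)-5,7-bis(benzyloxy)-2-[4-(benzyloxy)phenyl]-6-methoxy-3-[(trimethylsilyl)oxy]chroman-4-one | COc1c(OCc3ccccc3)cc2c(c1OCc1ccccc1)C(=O)[C@H](O[Si](C)(C)C)[C@@H](c1ccc(OCc3ccccc3)cc1)O2 | intermediate
14 | (2R,3R)-5,7-bis(benzyloxy)-2-[4-(benzyloxy)phenyl]-3-hydroxy-6-methoxychroman-4-one | COc1c(OCc3ccccc3)cc2c(c1OCc1ccccc1)C(=O)[C@H](O)[C@@H](c1ccc(OCc3ccccc3)cc1)O2 | intermediate
15 | (2R,3R)-5,7-bis(benzyloxy)-2-[4-(benzyloxy)phenyl]-6-methoxy-4-oxochroman-3-yl acetate | COc1c(OCc3ccccc3)cc2c(c1OCc1ccccc1)C(=O)[C@H](OC(C)=O)[C@@H](c1ccc(OCc3ccccc3)cc1)O2 | intermediate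
16 | 6-methoxyaromadendrin 3-O-acetate, (2R,3R)-5,7-dihydroxy-2-(4-hydroxyphenyl)-6-methoxy-4-oxochroman-3-yl acetate | COc1c(O)cc2c(c1O)C(=O)[C@H](OC(C)=O)[C@@H](c1ccc(O)cc1)O2 | target

**Count and risks**

Total steps: 8. Longest linear sequence: 7 steps (steps 1–4 and 6–8); step 5 is a one-step side branch.

Steps most likely to fail:

1. Step 6. The electron-rich, peri-substituted chromone may insert slowly, the enantioselectivity may be eroded by an uncatalysed addition to the silyl-activated chromone, and the trimethylsilyl enol ether may hydrolyse before it is oxidised. The fallback separates bond formation from enolate capture and sets out from 7. A Pd(II)/t-BuPyOx-catalysed asymmetric conjugate addition of commercial 4-(benzyloxy)phenylboronic acid (Pd(OCOCF3)2, the ligand enantiomer that gives the 2S product, NH4PF6, H2O, ClCH2CH2Cl, 60 °C) should give the isolable (2S)-5,7-bis(benzyloxy)-2-[4-(benzyloxy)phenyl]-6-methoxychroman-4-one F1. Soft enolisation (Me3SiOTf, Et3N, CH2Cl2, 0 °C), which avoids a free enolate and therefore ring opening, then gives enol silane 11, where the route is rejoined for the DMDO oxidation to 14.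

2. Step 2. The poorly soluble phenoxide may convert incompletely, the hydroquinone may be over-oxidised under alkaline persulfate, and a benzyl ether may be lost during the acidic sulfate hydrolysis. The fallback sets out from 2 and replaces the persulfate attack by a radical para-oxygenation. Teuber oxidation with Fremy's salt (potassium nitrosodisulfonate, KH2PO4 buffer, acetone/H2O, rt) should give 2-acetyl-3,5-bis(benzyloxy)-1,4-benzoquinone F2, and reduction with Na2S2O4 (EtOAc/H2O) returns to the route at hydroquinone 4.

3. Step 8. Hydrogenolysis of the benzylic C2–O1 bond (ring opening) may compete with ether cleavage, or debenzylation may stop part-way. The fallback sets out from 15 and removes the benzyl groups without hydrogen, by Lewis-acid cleavage with a cation scavenger (BCl3, pentamethylbenzene, CH2Cl2, −78 °C). It arrives directly at 16 and makes no new compound (F0).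

Further compounds
F1 | step 6 | (2S)-5,7-bis(benzyloxy)-2-[4-(benzyloxy)phenyl]-6-methoxychroman-4-one | COc1c(OCc3ccccc3)cc2c(c1OCc1ccccc1)C(=O)C[C@@H](c1ccc(OCc3ccccc3)cc1)O2
F2 | step 2 | 2-acetyl-3,5-bis(benzyloxy)-1,4-benzoquinone | O=C1C=C(OCc2ccccc2)C(=O)C(OCc2ccccc2)=C1C(C)=O
F0 | step 8 | none | none
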